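At 12.0 h, Monday's flask holds more first end groups, 42.1 %, than the plain second-order law through its first reading allows, 32.0 %. Two chemists dispute what this means for the same flask at the asked time.

| flask | first end groups | second end groups | remark | time |
|---|---|---|---|---|
| Monday's | 0.080 M | 1 equiv | the very flask that is asked about, followed so far |  |
| Sunday's | 0.080 M | 2 equiv | run made earlier |  |
| flask | 0.080 M | 1.00 equiv |  | 30 h |

| run | time / h | links / % | first end groups / % |
|---|---|---|---|
| Monday's | 1.50 | 21.0 | 79.0 |
| Monday's | 3.00 | 33.1 | 67.1 |
| Monday's | 5.00 | 42.8 | 57.9 |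
| Monday's | 6.00 | 46.3 | 53.6 |
| Monday's | 8.00 | 50.9 | 48.9 |
| Monday's | 10.0 | 54.9 | 44.9 |
| Monday's | 12.0 | 58.4 | 42.1 |
| Sunday's | 1.50 | 35.5 | 64.4 |
| Sunday's | 2.50 | 48.0 | 52.8 |
| Sunday's | 4.00 | 58.5 | 41.2 |
| Sunday's | 6.00 | 66.7 | 33.0 |
| Sunday's | 10.0 | 75.8 | 23.9 |
| Sunday's | 15.0 | 82.2 | 17.3 |
| Sunday's | 20.0 | 85.4 | 14.5 |

(each reading ± 0.5 percentage points)



- concentration of links at 30 h, in M
- concentration of first end groups at 30 h, in M

The first holds to that clock. Let a be the first end groups left, as a fraction of the charge. With equal charges, a = 1/(1 + κt), and Monday's first reading gives κ = 0.177 /h. So at 30 h she expects a = 15.8 %, or 0.0673 M of links.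

I hold to a ceiling. Around 11.0 h, Monday's a averages 43.5 % and falls at 0.0140 /h. If rate = κab, the fraction b of second end groups left is 18.2 %, a rough reading given the scatter. Define the waste ratio w as second end groups lost without forming a link, per link made: here w = 0.448. If w holds, equal charges cap links at 1/(1 + w) = 69.0 %. The gap to that ceiling takes 8.96 h at the present pace, less than the 19.0 h remaining, so I expect about 0.0552 M of links.

The forecast lands near my number on a different ground, "the slowdown tracks product": 0.055 M of links and 0.025 M of first end groups.

    first end groups + second end groups → links + released group (k = 2.40 /M/h)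
    crystals ⇌ released group, rate k2*(cs2 - [released group]) while solid is left; crystals form when [released group] > cs2 (solubility = 26.0 mM, k = 0.440 /h)
    2 second end groups → homo dimer (k = 0.770 /M/h)

The flask gives 0.0540 M of links and 0.0260 M of first end groups. The clock fits early, 65.3 % against 67.1 % at 3.00 h, but not at 30 h, 15.8 % against 32.5 %. Each homo dimer holds two second end groups, so w in this flask at 30.0 h is 0.427. In this flask at 30.0 h, second end groups, the limiting reagent, have less of their charge left, 3.6 %, than first end groups, 32 %. For a neighbouring flask charged with 0.32 M of first end groups, equivalents and time held, my w from Monday's readings reckons a ceiling of 0.221 M of links. That flask gives 0.227 M, with 0.020 % of its second end groups left.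

The numbers in the tables are calculated with made-up constants; noise was put on by code.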